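## Structural features

The target is an open-chain propan-1-one. C1 is the ketone carbon bound to ring A (2-hydroxy-4-methoxyphenyl), C2 is a methine bound to C3 of a 7-hydroxy-4H-chromen-4-one, and C3 is a methine carrying two 4-hydroxyphenyl rings. C2 is the only stereocentre (R); its neighbour C3 bears two identical aryl groups and is not stereogenic, so the problem is one of absolute configuration only. The C2–H bond is the fragile point, because it is alpha to the aryl ketone and allylic to the chromone C2=C3 bond, so a base can enolise it and erase the configuration. Other sensitive sites are chromone C2 (a vinylogous ester carbon that takes up hydroxide, amines and hard organometallics), the reducible chromone C2=C3 bond, and four phenols of which only the ring A oxygen at C4 is methylated. The real difficulty is to join three bulky groups (aroyl, chromonyl, diarylmethyl) to one sp3 carbon as a single enantiomer and then to create the last carbonyl next to it without losing it. The key step exploits ring A: the acyl carbon on C1 and the free hydroxyl on C2 sit on adjacent ring carbons, with the methoxy group on C4 para to the acyl group. C1 and C2 can therefore be the two carbons of an aryne that takes up the C(=O)–O unit of a carboxylic acid, while C6 carries a removable chlorine that steers the addition.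

## Logic of the disconnections

The structures of the key-step partners were checked against the target and needed no correction; the centre is R in 17, 24 and 25.

**25 from 24.** Three O–CH2Ph bonds and the ring A C6–Cl bond are put back. The phenols must be masked because a free phenoxide would add to the aryne, and the chlorine is needed as a regiochemical control element. All four groups fall in one reductive operation. The forward step must cleave benzylic C–O and aryl C–Cl bonds faster than it reduces the chromone C2=C3 bond, in a medium too weakly basic to enolise C2–H.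

**24 from 17 and 22.** The ring A C1–C(=O) and C2–O bonds are cut. The carboxyl carbon and the hydroxyl oxygen of an acid reappear as ketone and phenol on neighbouring ring carbons. This splits the molecule into a chiral acid holding three of the four aryl units and a simple arene, needs no protecting group for the ring A hydroxyl, and settles the methyl ether question because the methoxy group is on the arene from the start. The forward step needs regiocontrol (supplied by chlorine), heat for the acyl shift, and a stereocentre that survives both.

**22 from 20, 19 and 18.** The O–S bond of the triflate, the C–Si bond and the C–Br bond are cut in turn. An ortho-silylaryl triflate releases the aryne with fluoride under non-basic conditions, and the silicon is placed by an oxygen-to-carbon shift from an ortho-bromo silyl ether. Bromination must enter the one free position ortho to the hydroxyl, and halogen–metal exchange must choose bromine over chlorine.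

**17 from 16.** The O–C(CH3)3 bond is cut. The carboxyl group is needed free only for the key step, and a tert-butyl ester is removed by acid, which does not enolise the centre. The acid must spare the benzyl ethers and the chromone.

**16 from 14.** The chromone C2–C3 and O1–C2 bonds are cut, which removes C2 as a one-carbon unit at the formate oxidation level. The heterocycle is reduced to an ortho-hydroxyaryl ketone whose alpha methylene is the CH2 arm of a succinate. The condensation must take place at a hindered methylene without a base strong enough to epimerise the ester alpha centre.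

**14 from 13.** One O–CH2Ph bond is cut at the oxygen para to the ketone. The ortho hydroxyl is held in a hydrogen bond to the carbonyl, so the forward alkylation has to discriminate only between a chelated and a free phenol.

**13 from 8 and 10.** The aryl–carbonyl bond (future C4–C4a) and two acetal C–O bonds are cut. The acyl partner is an N-methoxy-N-methylamide and the aryl partner comes from the brominated carbon of a resorcinol, ortho and para to the two oxygens as the chromone requires. This separates the resorcinol ring from the chiral succinate. The step demands single addition, an untouched tert-butyl ester, and oxygen protection that falls in the acidic quench. Acetals are chosen over benzyl for this reason, and this is the main change to the precursor design: no Lewis acid is ever needed next to the tert-butyl ester.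

**10 from 9.** Two acetal C–O bonds are cut. Both hydroxyls receive the same group, so no regiochemical question arises.

**8 from 6.** The amide C–N bond is cut. The free carboxyl arm of the half-ester is the only acid present, so activation is unambiguous; it must be mild enough to leave the neighbouring ester alone.

**6 from 5.** The two C–H bonds at C3 and C4 are removed. The stereocentre becomes a trigonal alkene carbon whose partner bears two identical aryl groups (no E/Z issue) and which lies beta to a carboxylate that can chelate a metal. The catalyst must differentiate the faces of a tetrasubstituted alkene and must not cleave benzyl ethers.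

**5 from 2 and 3.** The C=C bond is cut. The condensation differentiates the two carboxyl groups by itself: the free acid ends on the CH2 arm (future chromone C4) and the ester on the alkene carbon (future ring A ketone carbon). The hindered, electron-rich diaryl ketone requires the irreversible lactone opening as driving force, and tert-butyl esters to suppress self-condensation.

**2 from 1.** Two O–CH2Ph bonds are cut; the phenols would otherwise be deprotonated and shut down the ketone.

## Other disconnections considered

**Alternative 1:** The cut is the C4–C3 bond of the pyranone, made at the chroman-4-one oxidation level.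

- Forward step: aldehyde–enone A1 is a 2-alkoxybenzaldehyde whose ether chain ends in a trisubstituted aryl enone that already holds ring A and the diarylmethyl group. It would be treated with a chiral aminoindanol-derived triazolium salt and KN(SiMe3)2. The carbene turns the aldehyde into an acyl anion equivalent that adds to the enone beta carbon (intramolecular Stetter reaction) and closes the six-membered ring. Protonation of the enolate at the alpha carbon then gives chroman-4-one A2, with ring centre S and exocyclic centre R.
- In its favour: the ring A ketone is present from the start as the activating group of the acceptor, so no late aryl ketone synthesis, no chlorine and no hydrodechlorination are needed. On this point the alternative is better than the chosen plan. The two oxygens of the resorcinol ring are differentiated from the outset by O-alkylation of a salicylaldehyde, which is also better.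
- Against it here: the acceptor carries a bulky diarylmethyl group on its alpha carbon, at the limit of what such closures accept. The centre that survives into the target is set only by the protonation that follows C–C bond formation, while the centre the catalyst controls directly (ring C3) is destroyed when A2 is dehydrogenated to the chromone. That oxidation has to be done on a 1,4-diketone in which the exocyclic C–H is about as acidic as the ring C–H.
- Comparison: on structure, the chosen plan forms the chromone at its final oxidation level and keeps the centre next to a carboxyl group until the penultimate step, whereas here it stays alpha to a ketone for two further steps. On mechanism, catalytic enantiocontrol in the ring-forming step is a real attraction. On step count the two are about equal, since A1 needs its own enone synthesis and the end game needs an extra oxidation.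

**Alternative 2:** The cut removes C4 from the chromone by breaking C4–C4a and C4–C3.

- Forward step: cyclopropanol A3 and aryl iodide A4 would be coupled with Pd(PPh3)4 under carbonylative conditions. Oxidative addition of A4 to zerovalent palladium and carbonyl insertion give an aroylpalladium species. The palladium alkoxide of A3 opens at its CH2–C(OH) bond to a homoenolate, and reductive elimination gives 1,4-diketone A5. Desilylation, the one-carbon condensation of step 8 and hydrogenolysis would follow.
- In its favour: the route is convergent, and the stereocentre is stored as a ring carbon of the cyclopropane, not alpha to a carbonyl, until the key step. Ring A arrives with its oxygen pattern and without a chlorine placeholder (better). A4 has its two oxygens differentiated as silyl and benzyl ethers, which is more direct than the acetal protection and selective benzylation of the chosen route (better).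
- Against it here: the ring-opened palladium homoenolate has a beta hydrogen on the stereogenic carbon, and beta-hydride elimination would give an enone and destroy the centre. Enantiopure A3 with its bulky diarylmethyl group needs a multi-step asymmetric synthesis of its own. From A5 onward the centre is alpha to the ring A ketone during a condensation near 100 °C, a longer exposure than in the chosen plan.
- Comparison: both plans use the same amide-acetal ring closure. The alternative makes both bonds to C4 in one step, while the chosen plan makes both bonds to ring A C1 and C2 in one step. The organopalladium step and the aryne step are equally untested on a substrate this hindered. The step count is equal at best, and the final hydrogenolysis has no C–Cl bond to cleave (equal or better).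

**Alternative 3:** The cut is ring A itself, at C1–C2 and C5–C6.

- Forward step: terminal ynone A6 would be made from 17 by acetylide addition to an activated derivative. With 1,3-dimethoxy-1-(trimethylsilyloxy)buta-1,3-diene A7 it undergoes a thermal [4+2] cycloaddition, the CH2 terminus of A7 bonding to the terminal alkyne carbon. The adduct aromatises by loss of its acetal methoxy group, and desilylation gives A8, which is 24 without chlorine.
- In its favour: the ring A substitution pattern is set by the polarisation of both partners, which is regiocontrol equal to or better than chlorine control. A8 needs only debenzylation (better). The ring-forming step is neutral and pericyclic, with no fluoride or base (better for the centre during that step). The route is shared up to 17 (equal).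
- Against it here: in A6 the stereocentre is alpha to an ynone, more acidic than in any compound of the chosen route and next to a Michael acceptor. Making A6 requires an acetylide in the presence of the chromone, which itself accepts organometallics at C2 and C4. The hindered ynone needs heat with a moisture-sensitive diene, and the chromone C2=C3 bond is a second, weak dienophile.
- Comparison: step economy is equal, since two extra steps from 17 to A6 are offset by the three steps to 22 that fall away. On structure, the chosen plan keeps the centre as a carboxylate until one step from the end, while the alternative carries it as its most labile ketone for two steps. On mechanism, the alternative is milder in the ring-forming step but harsher on the way to its substrate.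

Key step: step 13

Assumption: the S,S antipode of Et-DuPHOS is taken to deliver the S acid 6; should substrate 5 respond with the opposite sense, the R,R antipode is used under the same conditions.

Remark on descriptors: 6, 7, 8, 12, 13 and 14 are S and 15, 16, 17, 24 and 25 are R with the same arrangement in space, because the CH2 arm ranks below the diarylmethyl group until it becomes an sp2 carbon.

## Steps

Step 1
Reactants: 1 bis(4-hydroxyphenyl)methanone (4,4'-dihydroxybenzophenone)
Product: 2 bis[4-(benzyloxy)phenyl]methanone
Conditions: BnBr (2.2 equiv), K2CO3, DMF, 60 °C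
Reagents that add atoms: benzyl bromide, BrCc1ccccc1
Why: Williamson ether synthesis on both phenols; the benzyl ethers tolerate strong base, organomagnesium reagents, TFA and fluoride and fall together at the end.

Step 2
Reactants: 2 bis[4-(benzyloxy)phenyl]methanone; 3 di-tert-butyl succinate
Product: 5 4,4-bis[4-(benzyloxy)phenyl]-3-(tert-butoxycarbonyl)but-3-enoic acid, via paraconic lactone 4 (not isolated)
Conditions: KOtBu, t-BuOH, 82 °C; then aq. HCl
Reagents that add atoms: none
Why: Stobbe condensation: the succinate enolate adds to the ketone, the alkoxide closes onto the remote ester to lactone 4, and E1cb opening gives the half-ester with the free acid on the CH2 arm; the irreversible opening drives the hindered ketone, and two identical aryl groups leave no alkene isomers.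

Step 3
Reactants: 5 4,4-bis[4-(benzyloxy)phenyl]-3-(tert-butoxycarbonyl)but-3-enoic acid
Product: 6 (S)-4,4-bis[4-(benzyloxy)phenyl]-3-(tert-butoxycarbonyl)butanoic acid
Conditions: H2 (10 bar), [Rh(cod)((S,S)-Et-DuPHOS)]BF4 (2 mol %), NaOMe (10 mol %), MeOH, 25 °C
Reagents that add atoms: none
Why: Rhodium-catalysed asymmetric hydrogenation of a Stobbe-derived alkylidenesuccinate half-ester: carboxylate and alkene chelate the cationic rhodium bisphosphine and the C2-symmetric phospholane ligand lets H2 add to one face of prochiral C3, which sets the S centre; the homogeneous catalyst should leave the benzyl ethers intact.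

Step 4
Reactants: 6 (S)-4,4-bis[4-(benzyloxy)phenyl]-3-(tert-butoxycarbonyl)butanoic acid
Product: 8 tert-butyl (S)-2-{bis[4-(benzyloxy)phenyl]methyl}-4-[methoxy(methyl)amino]-4-oxobutanoate, via acyl imidazole 7 (not isolated)
Conditions: CDI, CH2Cl2, rt; then MeNH(OMe)·HCl, rt
Reagents that add atoms: N,O-dimethylhydroxylamine hydrochloride, CNOC.Cl
Why: Carboxyl activation as the acyl imidazole followed by aminolysis; the near-neutral conditions should leave the tert-butyl ester and the ester alpha centre untouched.

Step 5
Reactants: 9 4-bromobenzene-1,3-diol (4-bromoresorcinol)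
Product: 10 4-bromo-1,3-bis(tetrahydro-2H-pyran-2-yloxy)benzene (mixture of acetal diastereomers)
Conditions: 3,4-dihydro-2H-pyran, PPTS (cat.), CH2Cl2, rt
Reagents that add atoms: 3,4-dihydro-2H-pyran, C1=COCCC1
Why: Acid-catalysed acetalisation of both phenols; tetrahydropyranyl ethers tolerate magnesium and are later cleaved by dilute acid that spares a tert-butyl ester, and identical protection avoids any regiochemical question.

Step 6
Reactants: 10 4-bromo-1,3-bis(tetrahydro-2H-pyran-2-yloxy)benzene; 8 tert-butyl (S)-2-{bis[4-(benzyloxy)phenyl]methyl}-4-[methoxy(methyl)amino]-4-oxobutanoate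
Product: 13 tert-butyl (S)-2-{bis[4-(benzyloxy)phenyl]methyl}-4-(2,4-dihydroxyphenyl)-4-oxobutanoate, via aryl Grignard reagent 11 (not isolated), via bis-acetal ketone 12 (not isolated)
Conditions: 10, Mg, I2 (cat.), THF, 50 °C; then 8, THF, 0 °C to rt; then 1 M HCl, MeOH, rt
Reagents that add atoms: none
Why: Grignard addition to an N-methoxy-N-methylamide stops at the chelated tetrahedral adduct, so only the ketone forms and the hindered tert-butyl ester is not attacked; the methanolic acid quench releases ketone 12 and transfers both acetal groups to methanol in the same flask, and the stereocentre, beta to the new ketone, is not involved.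

Step 7
Reactants: 13 tert-butyl (S)-2-{bis[4-(benzyloxy)phenyl]methyl}-4-(2,4-dihydroxyphenyl)-4-oxobutanoate
Product: 14 tert-butyl (S)-4-[4-(benzyloxy)-2-hydroxyphenyl]-2-{bis[4-(benzyloxy)phenyl]methyl}-4-oxobutanoate
Conditions: BnBr (1.05 equiv), K2CO3, acetone, 50 °C
Reagents that add atoms: benzyl bromide, BrCc1ccccc1
Why: Regioselective Williamson ether synthesis: the ortho hydroxyl is locked in a hydrogen bond to the ketone, so the para phenoxide is the one that forms and is alkylated; K2CO3 is too weak to enolise the ester alpha centre.

Step 8
Reactants: 14 tert-butyl (S)-4-[4-(benzyloxy)-2-hydroxyphenyl]-2-{bis[4-(benzyloxy)phenyl]methyl}-4-oxobutanoate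
Product: 16 tert-butyl (R)-2-[7-(benzyloxy)-4-oxo-4H-chromen-3-yl]-3,3-bis[4-(benzyloxy)phenyl]propanoate, via enaminone 15 (not isolated)
Conditions: Me2NCH(OMe)2, toluene, 100 °C; then AcOH, 60 °C
Reagents that add atoms: N,N-dimethylformamide dimethyl acetal, COC(OC)N(C)C
Why: Amide-acetal condensation at the ketone methylene gives enaminone 15, and addition of the phenol to its beta carbon with loss of dimethylamine closes the pyranone, the same ring synthesis that turns 2-hydroxyphenyl benzyl ketones into isoflavones; the stereocentre is activated only by the tert-butyl ester and should not be enolised in this near-neutral medium.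

Step 9
Reactants: 16 tert-butyl (R)-2-[7-(benzyloxy)-4-oxo-4H-chromen-3-yl]-3,3-bis[4-(benzyloxy)phenyl]propanoate
Product: 17 (R)-2-[7-(benzyloxy)-4-oxo-4H-chromen-3-yl]-3,3-bis[4-(benzyloxy)phenyl]propanoic acid
Conditions: TFA, CH2Cl2 (1:4), 0 °C to rt
Reagents that add atoms: none
Why: Acid-mediated E1 cleavage of the tert-butyl ester with loss of 2-methylpropene; aryl benzyl ethers and the chromone tolerate dilute TFA at room temperature, and acid does not enolise the centre.

Step 10
Reactants: 18 2-chloro-4-methoxyphenol
Product: 19 2-bromo-6-chloro-4-methoxyphenol
Conditions: NBS, i-Pr2NH (cat.), CH2Cl2, 0 °C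
Reagents that add atoms: N-bromosuccinimide, O=C1CCC(=O)N1Br
Why: Electrophilic aromatic bromination directed by the free hydroxyl, the strongest donor; its para position is blocked by the methoxy group and one ortho position by chlorine, so bromine should enter C6, and the amine-catalysed variant favours ortho attack.

Step 11
Reactants: 19 2-bromo-6-chloro-4-methoxyphenol
Product: 20 (2-bromo-6-chloro-4-methoxyphenoxy)trimethylsilane
Conditions: (Me3Si)2NH, THF, 65 °C; concentrate
Reagents that add atoms: hexamethyldisilazane, C[Si](C)(C)N[Si](C)(C)C
Why: O-silylation of the phenol with loss of ammonia; it places silicon on oxygen ready for the shift to carbon in the next step.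

Step 12
Reactants: 20 (2-bromo-6-chloro-4-methoxyphenoxy)trimethylsilane
Product: 22 2-chloro-4-methoxy-6-(trimethylsilyl)phenyl trifluoromethanesulfonate, via lithium phenoxide 21 (not isolated)
Conditions: n-BuLi, THF, −78 °C; then Tf2O, −78 °C to rt
Reagents that add atoms: trifluoromethanesulfonic anhydride, O=S(=O)(OS(=O)(=O)C(F)(F)F)C(F)(F)F
Why: Bromine–lithium exchange is much faster than exchange at chlorine, the ortho-lithiated silyl ether undergoes a retro-Brook 1,3 shift of silicon from oxygen to carbon, and phenoxide 21 is trapped as the triflate; this is the standard way to ortho-silylaryl triflates.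

Step 13
Reactants: 17 (R)-2-[7-(benzyloxy)-4-oxo-4H-chromen-3-yl]-3,3-bis[4-(benzyloxy)phenyl]propanoic acid; 22 2-chloro-4-methoxy-6-(trimethylsilyl)phenyl trifluoromethanesulfonate
Product: 24 (R)-7-(benzyloxy)-3-{1,1-bis[4-(benzyloxy)phenyl]-3-(2-chloro-6-hydroxy-4-methoxyphenyl)-3-oxopropan-2-yl}-4H-chromen-4-one, via 3-chloro-5-methoxybenzyne 23 (not isolated)
Conditions: CsF (4 equiv), 22 (1.5 equiv), THF, 125 °C, sealed tube
Reagents that add atoms: none
Why: Fluoride attacks silicon in 22 and the aryl anion expels triflate to give aryne 23, while CsF turns 17 into its caesium carboxylate. The carboxylate oxygen adds to the aryne carbon remote from chlorine, which leaves the negative charge on the carbon next to chlorine, where the C–Cl dipole stabilises it. This aryl anion attacks the neighbouring ester carbonyl in a four-centre 1,3 acyl shift from oxygen to carbon, and collapse gives the ortho-acyl phenoxide, protonated to 24 on work-up; at 125 °C the shift should outrun protonation to the simple aryl ester. The closest known reaction type is the fluoride-induced insertion of arynes into the C–O bond of carboxylic acids to give ortho-hydroxyaryl ketones. No ring is closed and no stereocentre is formed; the R centre of 17 is only carried through, and as the alpha carbon of a carboxylate it is not deprotonated before the ketone exists. The step needs regioselectivity (oxygen to future C2, acyl to future C1), which the chlorine of 23 secures against the weak effect of the remote methoxy group, and chemoselectivity, which is secured because the carboxylate is the only nucleophile once every phenol is benzylated. In the product the ketone lies between chlorine and a phenoxide and carries two bulky alpha substituents, so the planar enolate needed for racemisation is strained and should form slowly.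

Step 14
Reactants: 24 (R)-7-(benzyloxy)-3-{1,1-bis[4-(benzyloxy)phenyl]-3-(2-chloro-6-hydroxy-4-methoxyphenyl)-3-oxopropan-2-yl}-4H-chromen-4-one
Product: 25 (R)-7-hydroxy-3-[3-(2-hydroxy-4-methoxyphenyl)-1,1-bis(4-hydroxyphenyl)-3-oxopropan-2-yl]-4H-chromen-4-one
Conditions: H2 (1 atm), 10% Pd/C, NaOAc, EtOAc/MeOH, rt
Reagents that add atoms: none
Why: Catalytic hydrogenolysis of three aryl benzyl ethers together with hydrodechlorination of the aryl chloride; NaOAc takes up the HCl so that neither acid nor a strong base meets the labile C2–H, and the hindered trisubstituted chromone C2=C3 bond should be reduced more slowly than the benzylic C–O and the C–Cl bonds are cleaved.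

## Compound list

1 | bis(4-hydroxyphenyl)methanone (4,4'-dihydroxybenzophenone) | O=C(c1ccc(O)cc1)c1ccc(O)cc1 | starting material
2 | bis[4-(benzyloxy)phenyl]methanone | O=C(c1ccc(OCc2ccccc2)cc1)c1ccc(OCc2ccccc2)cc1 | intermediate
3 | di-tert-butyl succinate | CC(C)(C)OC(=O)CCC(=O)OC(C)(C)C | starting material
4 | tert-butyl 2,2-bis[4-(benzyloxy)phenyl]-5-oxotetrahydrofuran-3-carboxylate (racemic paraconic lactone) | CC(C)(C)OC(=O)C1CC(=O)OC1(c2ccc(OCc3ccccc3)cc2)c2ccc(OCc3ccccc3)cc2 | intermediate (not isolated)
5 | 4,4-bis[4-(benzyloxy)phenyl]-3-(tert-butoxycarbonyl)but-3-enoic acid | CC(C)(C)OC(=O)C(CC(=O)O)=C(c1ccc(OCc2ccccc2)cc1)c1ccc(OCc2ccccc2)cc1 | intermediate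
6 | (S)-4,4-bis[4-(benzyloxy)phenyl]-3-(tert-butoxycarbonyl)butanoic acid | CC(C)(C)OC(=O)[C@@H](CC(=O)O)C(c1ccc(OCc2ccccc2)cc1)c1ccc(OCc2ccccc2)cc1 | intermediate
7 | tert-butyl (S)-2-{bis[4-(benzyloxy)phenyl]methyl}-4-(1H-imidazol-1-yl)-4-oxobutanoate | CC(C)(C)OC(=O)[C@@H](CC(=O)n1ccnc1)C(c1ccc(OCc2ccccc2)cc1)c1ccc(OCc2ccccc2)cc1 | intermediate (not isolated)
8 | tert-butyl (S)-2-{bis[4-(benzyloxy)phenyl]methyl}-4-[methoxy(methyl)amino]-4-oxobutanoate | CC(C)(C)OC(=O)[C@@H](CC(=O)N(C)OC)C(c1ccc(OCc2ccccc2)cc1)c1ccc(OCc2ccccc2)cc1 | intermediate
9 | 4-bromobenzene-1,3-diol (4-bromoresorcinol) | Oc1ccc(Br)c(O)c1 | starting material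
10 | 4-bromo-1,3-bis(tetrahydro-2H-pyran-2-yloxy)benzene (acetal centres unspecified) | Brc1ccc(OC2CCCCO2)cc1OC1CCCCO1 | intermediate
11 | [2,4-bis(tetrahydro-2H-pyran-2-yloxy)phenyl]magnesium bromide | Br[Mg]c1ccc(OC2CCCCO2)cc1OC1CCCCO1 | intermediate (not isolated)
12 | tert-butyl (S)-2-{bis[4-(benzyloxy)phenyl]methyl}-4-[2,4-bis(tetrahydro-2H-pyran-2-yloxy)phenyl]-4-oxobutanoate (acetal centres unspecified) | CC(C)(C)OC(=O)[C@@H](CC(=O)c1ccc(OC2CCCCO2)cc1OC1CCCCO1)C(c1ccc(OCc2ccccc2)cc1)c1ccc(OCc2ccccc2)cc1 | intermediate (not isolated)
13 | tert-butyl (S)-2-{bis[4-(benzyloxy)phenyl]methyl}-4-(2,4-dihydroxyphenyl)-4-oxobutanoate | CC(C)(C)OC(=O)[C@@H](CC(=O)c1ccc(O)cc1O)C(c1ccc(OCc2ccccc2)cc1)c1ccc(OCc2ccccc2)cc1 | intermediate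
14 | tert-butyl (S)-4-[4-(benzyloxy)-2-hydroxyphenyl]-2-{bis[4-(benzyloxy)phenyl]methyl}-4-oxobutanoate | CC(C)(C)OC(=O)[C@@H](CC(=O)c1ccc(OCc2ccccc2)cc1O)C(c1ccc(OCc2ccccc2)cc1)c1ccc(OCc2ccccc2)cc1 | intermediate
15 | tert-butyl (R)-3-[4-(benzyloxy)-2-hydroxybenzoyl]-2-{bis[4-(benzyloxy)phenyl]methyl}-4-(dimethylamino)but-3-enoate (alkene geometry unspecified) | CC(C)(C)OC(=O)[C@@H](C(=CN(C)C)C(=O)c1ccc(OCc2ccccc2)cc1O)C(c1ccc(OCc2ccccc2)cc1)c1ccc(OCc2ccccc2)cc1 | intermediate (not isolated)
16 | tert-butyl (R)-2-[7-(benzyloxy)-4-oxo-4H-chromen-3-yl]-3,3-bis[4-(benzyloxy)phenyl]propanoate | CC(C)(C)OC(=O)[C@@H](c1coc2cc(OCc3ccccc3)ccc2c1=O)C(c1ccc(OCc2ccccc2)cc1)c1ccc(OCc2ccccc2)cc1 | intermediate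
17 | (R)-2-[7-(benzyloxy)-4-oxo-4H-chromen-3-yl]-3,3-bis[4-(benzyloxy)phenyl]propanoic acid | OC(=O)[C@@H](c1coc2cc(OCc3ccccc3)ccc2c1=O)C(c1ccc(OCc2ccccc2)cc1)c1ccc(OCc2ccccc2)cc1 | intermediate
18 | 2-chloro-4-methoxyphenol | COc1ccc(O)c(Cl)c1 | starting material
19 | 2-bromo-6-chloro-4-methoxyphenol | COc1cc(Cl)c(O)c(Br)c1 | intermediate
20 | (2-bromo-6-chloro-4-methoxyphenoxy)trimethylsilane | COc1cc(Cl)c(O[Si](C)(C)C)c(Br)c1 | intermediate
21 | lithium 2-chloro-4-methoxy-6-(trimethylsilyl)phenoxide | COc1cc(Cl)c([O-])c([Si](C)(C)C)c1.[Li+] | intermediate (not isolated)
22 | 2-chloro-4-methoxy-6-(trimethylsilyl)phenyl trifluoromethanesulfonate | COc1cc(Cl)c(OS(=O)(=O)C(F)(F)F)c([Si](C)(C)C)c1 | intermediate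
23 | 3-chloro-5-methoxybenzyne (3-chloro-5-methoxy-1,2-didehydrobenzene) | COC1=CC#CC(Cl)=C1 | intermediate (not isolated)
24 | (R)-7-(benzyloxy)-3-{1,1-bis[4-(benzyloxy)phenyl]-3-(2-chloro-6-hydroxy-4-methoxyphenyl)-3-oxopropan-2-yl}-4H-chromen-4-one | COc1cc(Cl)c(C(=O)[C@@H](c2coc3cc(OCc4ccccc4)ccc3c2=O)C(c2ccc(OCc3ccccc3)cc2)c2ccc(OCc3ccccc3)cc2)c(O)c1 | intermediate
25 | (R)-7-hydroxy-3-[3-(2-hydroxy-4-methoxyphenyl)-1,1-bis(4-hydroxyphenyl)-3-oxopropan-2-yl]-4H-chromen-4-one | COc1ccc(C(=O)[C@@H](c2coc3cc(O)ccc3c2=O)C(c2ccc(O)cc2)c2ccc(O)cc2)c(O)c1 | target

## Step count and least certain steps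

Total: 14 steps. Longest linear sequence: 10 steps (1, 2, 3, 4, 6, 7, 8, 9, 13, 14).

**Step 13 (key step).** Three processes are the most likely to go wrong.
- The reaction may stop at O-arylation: the aryl anion may be protonated by the bifluoride formed from the acid, or may fail to reach the carbonyl of a doubly branched acyl group beside chlorine, so that only the aryl ester forms.
- The configuration may erode by enolisation of the new ketone in hot fluoride medium.
- The ortho-chloroaryl anion may lose chloride and form a second aryne.

A first adjustment within the same approach is to use the dried caesium salt of 17, which removes the only proton source. The fallback abandons the aryne and sets out from 17. Thiophenol, EDC·HCl and catalytic DMAP in CH2Cl2 at 0 °C would give S-phenyl (R)-2-[7-(benzyloxy)-4-oxo-4H-chromen-3-yl]-3,3-bis[4-(benzyloxy)phenyl]propanethioate F1. A Liebeskind–Srogl coupling of this thioester with commercial (2,4-dimethoxyphenyl)boronic acid would follow, using Pd2(dba)3, tri(2-furyl)phosphine and Cu(O2CC4H3S) (the thiophene-2-carboxylate of monovalent copper) in THF at 50 °C. These neutral conditions are known to preserve alpha-stereocentres of thioesters, and the product would be (R)-7-(benzyloxy)-3-{1,1-bis[4-(benzyloxy)phenyl]-3-(2,4-dimethoxyphenyl)-3-oxopropan-2-yl}-4H-chromen-4-one F2. BCl3 with pentamethylbenzene in CH2Cl2 (−78 °C to 0 °C) would then remove the three benzyl groups and, by chelation to the ketone, only the methyl ether ortho to it. The fallback returns to the route at 25.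

**Step 3.** The tetrasubstituted alkene with two aryl groups may bind the rhodium catalyst poorly, which would mean slow uptake of hydrogen or poor facial selectivity. The fallback sets out from 5. Conjugate reduction with Mg in MeOH, which reduces beta-aryl unsaturated esters and leaves benzyl ethers alone, would give racemic 4,4-bis[4-(benzyloxy)phenyl]-3-(tert-butoxycarbonyl)butanoic acid F3. The enantiomers would be separated by preparative chromatography on a chiral stationary phase, and the S enantiomer rejoins the route at 6.

**Step 8.** Condensation at a methylene flanked by the ketone and a fully substituted methine may be slow, which would let O-methylation of the phenol by the acetal or slow epimerisation at the ester alpha carbon compete. The fallback sets out from 14. A Claisen condensation with ethyl formate and NaH in THF at 0 °C proceeds through the dianion, which places the charge on the ketone side and not on the ester alpha carbon. It would give tert-butyl (2R)-2-[7-(benzyloxy)-2-hydroxy-4-oxo-3,4-dihydro-2H-chromen-3-yl]-3,3-bis[4-(benzyloxy)phenyl]propanoate F4, the cyclic hemiacetal of the formyl ketone. Catalytic p-toluenesulfonic acid in toluene would dehydrate it, and the fallback returns at 16.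

**Step 14.** The chromone C2=C3 bond may be over-reduced while the chlorine on an electron-rich ring is still being removed, or C–Cl cleavage may stay incomplete. The fallback sets out from 24 and separates the two tasks. BCl3 with pentamethylbenzene in CH2Cl2 at −78 °C would cleave the benzyl ethers without any reductant and give (R)-3-[3-(2-chloro-6-hydroxy-4-methoxyphenyl)-1,1-bis(4-hydroxyphenyl)-3-oxopropan-2-yl]-7-hydroxy-4H-chromen-4-one F5. A palladium-catalysed transfer hydrodechlorination with Pd(OAc)2, P(t-Bu)3·HBF4 and HCO2Na in DMF at 60 °C would then remove the chlorine, and the fallback returns at 25.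

## Further compounds

F1 | step 13 | S-phenyl (R)-2-[7-(benzyloxy)-4-oxo-4H-chromen-3-yl]-3,3-bis[4-(benzyloxy)phenyl]propanethioate | O=C(Sc1ccccc1)[C@@H](c1coc2cc(OCc3ccccc3)ccc2c1=O)C(c1ccc(OCc2ccccc2)cc1)c1ccc(OCc2ccccc2)cc1
F2 | step 13 | (R)-7-(benzyloxy)-3-{1,1-bis[4-(benzyloxy)phenyl]-3-(2,4-dimethoxyphenyl)-3-oxopropan-2-yl}-4H-chromen-4-one | COc1ccc(C(=O)[C@@H](c2coc3cc(OCc4ccccc4)ccc3c2=O)C(c2ccc(OCc3ccccc3)cc2)c2ccc(OCc3ccccc3)cc2)c(OC)c1
F3 | step 3 | racemic 4,4-bis[4-(benzyloxy)phenyl]-3-(tert-butoxycarbonyl)butanoic acid | CC(C)(C)OC(=O)C(CC(=O)O)C(c1ccc(OCc2ccccc2)cc1)c1ccc(OCc2ccccc2)cc1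
F4 | step 8 | tert-butyl (2R)-2-[7-(benzyloxy)-2-hydroxy-4-oxo-3,4-dihydro-2H-chromen-3-yl]-3,3-bis[4-(benzyloxy)phenyl]propanoate (ring centres unspecified) | CC(C)(C)OC(=O)[C@@H](C1C(O)Oc2cc(OCc3ccccc3)ccc2C1=O)C(c1ccc(OCc2ccccc2)cc1)c1ccc(OCc2ccccc2)cc1
F5 | step 14 | (R)-3-[3-(2-chloro-6-hydroxy-4-methoxyphenyl)-1,1-bis(4-hydroxyphenyl)-3-oxopropan-2-yl]-7-hydroxy-4H-chromen-4-one | COc1cc(Cl)c(C(=O)[C@@H](c2coc3cc(O)ccc3c2=O)C(c2ccc(O)cc2)c2ccc(O)cc2)c(O)c1
A1 | alternative 1 | 4-(benzyloxy)-2-[(4-[2-(benzyloxy)-4-methoxyphenyl]-3-{bis[4-(benzyloxy)phenyl]methyl}-4-oxobut-2-en-1-yl)oxy]benzaldehyde (alkene geometry unspecified) | COc1ccc(C(=O)C(=CCOc2cc(OCc3ccccc3)ccc2C=O)C(c2ccc(OCc3ccccc3)cc2)c2ccc(OCc3ccccc3)cc2)c(OCc2ccccc2)c1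
A2 | alternative 1 | (3S)-7-(benzyloxy)-3-{(2R)-1-[2-(benzyloxy)-4-methoxyphenyl]-3,3-bis[4-(benzyloxy)phenyl]-1-oxopropan-2-yl}-2,3-dihydro-4H-chromen-4-one | COc1ccc(C(=O)[C@@H]([C@H]2COc3cc(OCc4ccccc4)ccc3C2=O)C(c2ccc(OCc3ccccc3)cc2)c2ccc(OCc3ccccc3)cc2)c(OCc2ccccc2)c1
A3 | alternative 2 | (2S)-1-[2-(benzyloxy)-4-methoxyphenyl]-2-{bis[4-(benzyloxy)phenyl]methyl}cyclopropan-1-ol (carbinol centre unspecified) | OC1(c2ccc(OC)cc2OCc2ccccc2)C[C@H]1C(c1ccc(OCc2ccccc2)cc1)c1ccc(OCc2ccccc2)cc1
A4 | alternative 2 | [5-(benzyloxy)-2-iodophenoxy](tert-butyl)dimethylsilane | CC(C)(C)[Si](C)(C)Oc1cc(OCc2ccccc2)ccc1I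
A5 | alternative 2 | (S)-2-{bis[4-(benzyloxy)phenyl]methyl}-1-[2-(benzyloxy)-4-methoxyphenyl]-4-[4-(benzyloxy)-2-(tert-butyldimethylsilyloxy)phenyl]butane-1,4-dione | COc1ccc(C(=O)[C@@H](CC(=O)c2ccc(OCc3ccccc3)cc2O[Si](C)(C)C(C)(C)C)C(c2ccc(OCc3ccccc3)cc2)c2ccc(OCc3ccccc3)cc2)c(OCc2ccccc2)c1
A6 | alternative 3 | (R)-7-(benzyloxy)-3-{1,1-bis[4-(benzyloxy)phenyl]-3-oxopent-4-yn-2-yl}-4H-chromen-4-one | C#CC(=O)[C@@H](c1coc2cc(OCc3ccccc3)ccc2c1=O)C(c1ccc(OCc2ccccc2)cc1)c1ccc(OCc2ccccc2)cc1
A7 | alternative 3 | 1,3-dimethoxy-1-(trimethylsilyloxy)buta-1,3-diene | COC(=C)C=C(OC)O[Si](C)(C)C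
A8 | alternative 3 | (R)-7-(benzyloxy)-3-{1,1-bis[4-(benzyloxy)phenyl]-3-(2-hydroxy-4-methoxyphenyl)-3-oxopropan-2-yl}-4H-chromen-4-one | COc1ccc(C(=O)[C@@H](c2coc3cc(OCc4ccccc4)ccc3c2=O)C(c2ccc(OCc3ccccc3)cc2)c2ccc(OCc3ccccc3)cc2)c(O)c1
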